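**Remark on the chemistry:** labdane numbering (C1–C20) is used throughout. The target is read as the 14,15-diacetate of ent-labd-7-ene-13,14,15-triol (5R,9R,10R,13S,14R). Its side-chain pattern is the one that arises by anti opening of an E-13,14-epoxide.

## Retrosynthetic overview

1. Side chain: diacetate ⇐ (13S,14R)-triol ⇐ (13R,14R)-13,14-epoxy-15-ol (water opens C13 with inversion) ⇐ ent-labda-7,13E-dien-15-ol (Sharpless epoxidation). C12–C13 comes from a B-alkyl Suzuki coupling of a 9-vinyl decalin with the E-enol triflate of methyl acetoacetate.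
2. C9: the vinyl group and the C9–H come from the C9 ketone of a bicyclic enone, by vinyl addition and palladium/formate hydrogenolysis of the tertiary allylic carbonate.
3. Ring order: ring B is bought as (S)-(+)-carvone. Its ring carbons are C5–C10, its enone is C9=O/C7=C8 with the C17 methyl, and its isopropenyl group is C4 with C18/C19. Ring A is formed second, by the C3–C4 bond.
4. Enabling feature: the gem-dimethyl quaternary carbon C4 of ring A sits on the ring-fusion carbon C5, so it is the Markovnikov hydrogen-atom-transfer product of carvone's isopropenyl group. The tertiary C4 radical closes ring A 6-exo onto C3, carried as an aldehyde tosylhydrazone on the C10 arm, and the acceptor then leaves as sulfinate and N2, so nothing has to be removed afterwards.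
5. C10 (methyl and the C1–C3 arm) is set first by two α′-alkylations of carvone. The arm enters anti to the isopropenyl group, which fixes the trans ring fusion.

Key step: step 5

## Route

Step 1
Reactants: 1 (S)-(+)-carvone
Product: 3 (5S)-2,6-dimethyl-5-(prop-1-en-2-yl)cyclohex-2-en-1-one (C6 epimer mixture), via lithium dienolate 2 (not isolated)
Conditions: LiN(iPr)2, THF, −78 °C; MeI, −78 → 0 °C
Reagents that add atoms: iodomethane (CI)
Why: Kinetic α′-deprotonation of the enone and C-methylation of the cross-conjugated lithium dienolate (enolate alkylation) should install C20; the epimer mixture at C10 is erased by the enolisation in step 2.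

Step 2
Reactants: 3 (5S)-2,6-dimethyl-5-(prop-1-en-2-yl)cyclohex-2-en-1-one
Product: 5 (5R,6R)-2,6-dimethyl-5-(prop-1-en-2-yl)-6-(prop-2-yn-1-yl)cyclohex-2-en-1-one, via lithium enolate 4 (not isolated)
Conditions: LiN(iPr)2, THF/DMPU, −78 → 0 °C; HC≡CCH2Br, −78 → 23 °C
Reagents that add atoms: 3-bromoprop-1-yne (C#CCBr)
Why: Second enolate alkylation, in which the tetrasubstituted enolate should be propargylated on the face anti to the neighbouring C5 isopropenyl group (held pseudoaxial by allylic strain with the C10 methyl), placing the C1–C3 arm trans to isopropenyl and fixing quaternary C10.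

Step 3
Reactants: 5 (5R,6R)-2,6-dimethyl-5-(prop-1-en-2-yl)-6-(prop-2-yn-1-yl)cyclohex-2-en-1-one
Product: 6 3-[(1R,6R)-1,3-dimethyl-2-oxo-6-(prop-1-en-2-yl)cyclohex-3-en-1-yl]propanal
Conditions: [CpRu(MeCN)3]PF6 (5 mol %), 5,5′-bis(trifluoromethyl)-2,2′-bipyridine (5 mol %), NMP/H2O 4:1, 25 °C
Reagents that add atoms: water (O)
Why: Ruthenium-vinylidene-mediated anti-Markovnikov hydration of the terminal alkyne should give the aldehyde at C3 and leave the enone and the 1,1-disubstituted alkene untouched.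

Step 4
Reactants: 6 3-[(1R,6R)-1,3-dimethyl-2-oxo-6-(prop-1-en-2-yl)cyclohex-3-en-1-yl]propanal
Product: 7 N′-{(1E)-3-[(1R,6R)-1,3-dimethyl-2-oxo-6-(prop-1-en-2-yl)cyclohex-3-en-1-yl]propylidene}-4-methylbenzenesulfonohydrazide
Conditions: TsNHNH2, MeOH, 23 °C
Reagents that add atoms: 4-methylbenzenesulfonohydrazide (Cc1ccc(cc1)S(=O)(=O)NN)
Why: Hydrazone formation should occur only at the aldehyde, because the conjugated C9 ketone is flanked by the quaternary C10 and reacts far more slowly.

Step 5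
Reactants: 7 N′-{(1E)-3-[(1R,6R)-1,3-dimethyl-2-oxo-6-(prop-1-en-2-yl)cyclohex-3-en-1-yl]propylidene}-4-methylbenzenesulfonohydrazide
Product: 10 (4aR,8aR)-2,5,5,8a-tetramethyl-4a,5,6,7,8,8a-hexahydronaphthalen-1(4H)-one, via cyclised N′-alkyl-N-tosylhydrazide 8 (not isolated), via monoalkyl diazene 9 (not isolated)
Conditions: Fe(acac)3 (30 mol %), PhSiH3, EtOH, 60 °C; then Et3N, 75 °C
Reagents that add atoms: none
Why: The iron hydride formed from Fe(acac)3 and PhSiH3 transfers a hydrogen atom to the CH2 terminus of the isopropenyl group (Markovnikov MHAT), the tertiary C4 radical adds to the hydrazone carbon C3, the hydrazinyl radical is reduced and protonated to hydrazide 8, and base-induced loss of p-toluenesulfinate and then of N2 from diazene 9 leaves C3 as CH2. The closest known reaction types are the MHAT hydromethylation of alkenes with formaldehyde sulfonylhydrazones and the HAT-triggered intramolecular reductive alkylation of alkenes with tosylhydrazones. Ring A is closed in the 6-exo-trig mode (radical at C4, acceptor carbon C3 of the C=N bond, chain C4–C5–C10–C1–C2–C3). No permanent stereocentre is created (C4 carries two methyls and the C3 centre of 8 is erased), and the ring fusion has to be trans because the preset C5 and C10 centres hold the radical and the acceptor arm trans-diequatorial on ring B. The step needs chemoselective hydrogen-atom transfer to the electron-rich 1,1-disubstituted alkene over the electron-poor C7=C8 enone, which MHAT provides and the geometry reinforces, since the C4 radical could reach the enone only through a four-membered or a five-membered endo closure. It also needs cyclisation to outrun reduction of the radical, which the strongly radical-accepting C=N bond and the quaternary C10 in the tether should secure.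

Step 6
Reactants: 10 (4aR,8aR)-2,5,5,8a-tetramethyl-4a,5,6,7,8,8a-hexahydronaphthalen-1(4H)-one
Product: 12 (1R,4aR,8aR)-1-ethenyl-2,5,5,8a-tetramethyl-1,4,4a,5,6,7,8,8a-octahydronaphthalen-1-yl methyl carbonate, via bromomagnesium alkoxide 11 (not isolated)
Conditions: CH2=CHMgBr, THF, 0 → 23 °C; then ClCO2Me, 0 → 23 °C
Reagents that add atoms: vinylmagnesium bromide (C=C[Mg]Br); methyl chloroformate (COC(=O)Cl)
Why: 1,2-Addition of the vinyl Grignard reagent to the enone carbonyl from the face anti to the axial C10 methyl (carbonyl addition) and O-acylation of the magnesium alkoxide should give the tertiary allylic carbonate, whose C9 configuration is erased in step 7 so that either epimer is usable.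

Step 7
Reactants: 12 (1R,4aR,8aR)-1-ethenyl-2,5,5,8a-tetramethyl-1,4,4a,5,6,7,8,8a-octahydronaphthalen-1-yl methyl carbonate
Product: 13 (1R,4aR,8aR)-1-ethenyl-2,5,5,8a-tetramethyl-1,4,4a,5,6,7,8,8a-octahydronaphthalene
Conditions: Pd(acac)2 (5 mol %), n-Bu3P (5 mol %), HCO2H, Et3N, THF, 23 → 50 °C
Reagents that add atoms: none
Why: In this palladium-catalysed formate hydrogenolysis of an allylic carbonate (Tsuji reduction), zerovalent palladium ionises the carbonate to an allylpalladium formate held at the unhindered C12 terminus, and after loss of CO2 the hydride should be delivered to the more substituted terminus C9 from the face anti to the axial C10 methyl, which gives the terminal vinyl group, keeps C7=C8 in place and sets C9 as 9R.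

Step 8
Reactants: 14 methyl acetoacetate
Product: 15 methyl (2E)-3-{[(trifluoromethyl)sulfonyl]oxy}but-2-enoate
Conditions: Tf2O, aq. Me4NOH, hexane, 5 °C
Reagents that add atoms: trifluoromethanesulfonic anhydride (O=S(=O)(OS(=O)(=O)C(F)(F)F)C(F)(F)F)
Why: O-Sulfonylation of the β-keto ester enolate with a non-chelating tetramethylammonium counter-ion should give the E-enol triflate (stereoselective enol triflate formation).

Step 9
Reactants: 13 (1R,4aR,8aR)-1-ethenyl-2,5,5,8a-tetramethyl-1,4,4a,5,6,7,8,8a-octahydronaphthalene; 15 methyl (2E)-3-{[(trifluoromethyl)sulfonyl]oxy}but-2-enoate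
Product: 17 methyl (2E)-3-methyl-5-[(1R,4aR,8aR)-2,5,5,8a-tetramethyl-1,4,4a,5,6,7,8,8a-octahydronaphthalen-1-yl]pent-2-enoate, via B-alkyl-9-BBN adduct 16 (not isolated)
Conditions: 9-BBN, THF, 0 → 23 °C; then 15, PdCl2(dppf) (5 mol %), aq. K3PO4, DMF, 23 → 50 °C
Reagents that add atoms: none
Why: 9-BBN should add only to the monosubstituted vinyl group (anti-Markovnikov, boron on C12), and the B-alkyl Suzuki–Miyaura coupling with the activated enol triflate forms C12–C13 with retention of the E geometry.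

Step 10
Reactants: 17 methyl (2E)-3-methyl-5-[(1R,4aR,8aR)-2,5,5,8a-tetramethyl-1,4,4a,5,6,7,8,8a-octahydronaphthalen-1-yl]pent-2-enoate
Product: 18 (2E)-3-methyl-5-[(1R,4aR,8aR)-2,5,5,8a-tetramethyl-1,4,4a,5,6,7,8,8a-octahydronaphthalen-1-yl]pent-2-en-1-ol
Conditions: iBu2AlH, CH2Cl2, −78 °C
Reagents that add atoms: none
Why: 1,2-Reduction of the conjugated ester with iBu2AlH (ester reduction) should give the E-allylic alcohol without touching either alkene.

Step 11
Reactants: 18 (2E)-3-methyl-5-[(1R,4aR,8aR)-2,5,5,8a-tetramethyl-1,4,4a,5,6,7,8,8a-octahydronaphthalen-1-yl]pent-2-en-1-ol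
Product: 19 [(2R,3R)-3-methyl-3-{2-[(1R,4aR,8aR)-2,5,5,8a-tetramethyl-1,4,4a,5,6,7,8,8a-octahydronaphthalen-1-yl]ethyl}oxiran-2-yl]methanol
Conditions: Ti(OiPr)4 (10 mol %), D-(−)-diethyl tartrate (12 mol %), t-BuOOH, 4 Å MS, CH2Cl2, −20 °C
Reagents that add atoms: tert-butyl hydroperoxide (CC(C)(C)OO)
Why: Sharpless asymmetric epoxidation is chemoselective for the allylic alcohol over C7=C8 and, with D-(−)-diethyl tartrate on an E-trisubstituted allylic alcohol, should deliver oxygen under reagent control to give the (13R,14R)-epoxide.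

Step 12
Reactants: 19 [(2R,3R)-3-methyl-3-{2-[(1R,4aR,8aR)-2,5,5,8a-tetramethyl-1,4,4a,5,6,7,8,8a-octahydronaphthalen-1-yl]ethyl}oxiran-2-yl]methanol
Product: 20 (2R,3S)-3-methyl-5-[(1R,4aR,8aR)-2,5,5,8a-tetramethyl-1,4,4a,5,6,7,8,8a-octahydronaphthalen-1-yl]pentane-1,2,3-triol
Conditions: HClO4 (cat.), THF/H2O 3:1, 0 → 23 °C
Reagents that add atoms: water (O)
Why: In this acid-catalysed epoxide hydrolysis, water should open the protonated trisubstituted epoxide at the tertiary carbon C13 with inversion (borderline SN2), turning (13R,14R) into the (13S,14R)-triol while C14 keeps its C–O bond.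

Step 13
Reactants: 20 (2R,3S)-3-methyl-5-[(1R,4aR,8aR)-2,5,5,8a-tetramethyl-1,4,4a,5,6,7,8,8a-octahydronaphthalen-1-yl]pentane-1,2,3-triol
Product: 21 (2R,3S)-3-hydroxy-3-methyl-5-[(1R,4aR,8aR)-2,5,5,8a-tetramethyl-1,4,4a,5,6,7,8,8a-octahydronaphthalen-1-yl]pentane-1,2-diyl diacetate
Conditions: Ac2O, pyridine, DMAP (cat.), CH2Cl2, 0 → 23 °C
Reagents that add atoms: acetic anhydride (CC(=O)OC(C)=O)
Why: Acetylation should esterify the primary C15 and the secondary C14 hydroxyl groups and leave the tertiary C13 hydroxyl free (acylation selective by steric class).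

## Compound list

1 | (S)-(+)-carvone, (5S)-2-methyl-5-(prop-1-en-2-yl)cyclohex-2-en-1-one | O=C1C(C)=CC[C@H](C(C)=C)C1 | starting material
2 | lithium dienolate of 1 (α′-enolate) | [Li]OC1=C[C@@H](C(C)=C)CC=C1C | intermediate (not isolated)
3 | (5S)-2,6-dimethyl-5-(prop-1-en-2-yl)cyclohex-2-en-1-one, C6 epimer mixture | O=C1C(C)=CC[C@H](C(C)=C)C1C | intermediate
4 | lithium enolate of 3 (tetrasubstituted α′-enolate) | [Li]OC1=C(C)[C@@H](C(C)=C)CC=C1C | intermediate (not isolated)
5 | (5R,6R)-2,6-dimethyl-5-(prop-1-en-2-yl)-6-(prop-2-yn-1-yl)cyclohex-2-en-1-one | O=C1C(C)=CC[C@H](C(C)=C)[C@@]1(C)CC#C | intermediate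
6 | 3-[(1R,6R)-1,3-dimethyl-2-oxo-6-(prop-1-en-2-yl)cyclohex-3-en-1-yl]propanal | O=C1C(C)=CC[C@H](C(C)=C)[C@@]1(C)CCC=O | intermediate
7 | E-tosylhydrazone of aldehyde 6 | O=C1C(C)=CC[C@H](C(C)=C)[C@@]1(C)CC/C=N/NS(=O)(=O)c1ccc(C)cc1 | intermediate
8 | cyclised hydrazide: enone 10 carrying a 2-tosylhydrazinyl group at C3 (labdane numbering), C3 epimers | O=C1C(C)=CC[C@@H]2C(C)(C)C(NNS(=O)(=O)c3ccc(C)cc3)CC[C@@]12C | intermediate (not isolated)
9 | monoalkyl diazene: enone 10 carrying N=NH at C3, C3 epimers | O=C1C(C)=CC[C@@H]2C(C)(C)C(N=N)CC[C@@]12C | intermediate (not isolated)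
10 | (4aR,8aR)-2,5,5,8a-tetramethyl-4a,5,6,7,8,8a-hexahydronaphthalen-1(4H)-one (trans-fused bicyclic enone) | O=C1C(C)=CC[C@@H]2C(C)(C)CCC[C@@]12C | intermediate
11 | bromomagnesium (1R,4aR,8aR)-1-ethenyl-2,5,5,8a-tetramethyl-1,4,4a,5,6,7,8,8a-octahydronaphthalen-1-olate | C=C[C@@]1(O[Mg]Br)C(C)=CC[C@@H]2C(C)(C)CCC[C@@]12C | intermediate (not isolated)
12 | (1R,4aR,8aR)-1-ethenyl-2,5,5,8a-tetramethyl-1,4,4a,5,6,7,8,8a-octahydronaphthalen-1-yl methyl carbonate | C=C[C@@]1(OC(=O)OC)C(C)=CC[C@@H]2C(C)(C)CCC[C@@]12C | intermediate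
13 | (1R,4aR,8aR)-1-ethenyl-2,5,5,8a-tetramethyl-1,4,4a,5,6,7,8,8a-octahydronaphthalene | C=C[C@@H]1C(C)=CC[C@@H]2C(C)(C)CCC[C@@]12C | intermediate
14 | methyl acetoacetate | COC(=O)CC(C)=O | starting material
15 | methyl (2E)-3-{[(trifluoromethyl)sulfonyl]oxy}but-2-enoate | COC(=O)/C=C(\C)OS(=O)(=O)C(F)(F)F | intermediate
16 | 9-{2-[(1R,4aR,8aR)-2,5,5,8a-tetramethyl-1,4,4a,5,6,7,8,8a-octahydronaphthalen-1-yl]ethyl}-9-borabicyclo[3.3.1]nonane | C1CC2CCCC(C1)B2CC[C@@H]1C(C)=CC[C@@H]2C(C)(C)CCC[C@@]12C | intermediate (not isolated)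
17 | methyl (2E)-3-methyl-5-[(1R,4aR,8aR)-2,5,5,8a-tetramethyl-1,4,4a,5,6,7,8,8a-octahydronaphthalen-1-yl]pent-2-enoate (methyl ent-labda-7,13E-dien-15-oate) | COC(=O)/C=C(\C)CC[C@@H]1C(C)=CC[C@@H]2C(C)(C)CCC[C@@]12C | intermediate
18 | (2E)-3-methyl-5-[(1R,4aR,8aR)-2,5,5,8a-tetramethyl-1,4,4a,5,6,7,8,8a-octahydronaphthalen-1-yl]pent-2-en-1-ol (ent-labda-7,13E-dien-15-ol) | OC/C=C(\C)CC[C@@H]1C(C)=CC[C@@H]2C(C)(C)CCC[C@@]12C | intermediate
19 | [(2R,3R)-3-methyl-3-{2-[(1R,4aR,8aR)-2,5,5,8a-tetramethyl-1,4,4a,5,6,7,8,8a-octahydronaphthalen-1-yl]ethyl}oxiran-2-yl]methanol ((13R,14R)-epoxide) | OC[C@H]1O[C@]1(C)CC[C@@H]2C(C)=CC[C@@H]3C(C)(C)CCC[C@@]23C | intermediate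
20 | (2R,3S)-3-methyl-5-[(1R,4aR,8aR)-2,5,5,8a-tetramethyl-1,4,4a,5,6,7,8,8a-octahydronaphthalen-1-yl]pentane-1,2,3-triol ((13S,14R)-triol) | OC[C@@H](O)[C@@](C)(O)CC[C@@H]1C(C)=CC[C@@H]2C(C)(C)CCC[C@@]12C | intermediate
21 | (2R,3S)-3-hydroxy-3-methyl-5-[(1R,4aR,8aR)-2,5,5,8a-tetramethyl-1,4,4a,5,6,7,8,8a-octahydronaphthalen-1-yl]pentane-1,2-diyl diacetate | CC(=O)OC[C@@H](OC(C)=O)[C@@](C)(O)CC[C@@H]1C(C)=CC[C@@H]2C(C)(C)CCC[C@@]12C | target

## Step count and risks

Total step count: 13. Longest linear sequence: 12 (steps 1–7 and 9–13; step 8 makes fragment 2).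

The three steps most likely to fail:

**Step 5 (key step).** The tertiary C4 radical may be reduced before it cyclises, which would simply hydrogenate the isopropenyl group, or the hydrazide may not lose sulfinate and N2 cleanly. The fallback closes the same C3–C4 bond by a radical conjugate addition and removes an ester afterwards. It sets out from 3: LiN(iPr)2 and methyl 2-(bromomethyl)acrylate should give, by the same anti alkylation as in step 2, methyl 2-{[(1R,6R)-1,3-dimethyl-2-oxo-6-(prop-1-en-2-yl)cyclohex-3-en-1-yl]methyl}prop-2-enoate F1. Fe(acac)3 and PhSiH3 in EtOH at 60 °C then add the C4 radical 6-endo to the CH2 terminus of the acrylate and should give methyl (4aR,8aR)-4,4,7,8a-tetramethyl-8-oxo-1,2,3,4,4a,5,8,8a-octahydronaphthalene-2-carboxylate F2. LiOH in THF/H2O gives the corresponding carboxylic acid F3, and photochemical hydrodecarboxylation (acridinium photocatalyst, thiophenol, blue light) comes back to the route at 10.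

**Step 7.** The hydride may be delivered to the wrong terminus of the dienyl-palladium system (C12 or C7), giving conjugated dienes, or the tertiary carbonate may ionise or eliminate already in step 6. The fallback builds the vinyl group one carbon at a time and sets C9 by hydroboration. It sets out from 10: Wittig methylenation (Ph3PCH3Br, KOtBu, toluene, 90 °C) gives (4aR,8aR)-2,5,5,8a-tetramethyl-1-methylidene-1,4,4a,5,6,7,8,8a-octahydronaphthalene F4. 9-BBN followed by NaOH/H2O2 should add at the exocyclic terminus from the face anti to the C10 methyl and give ent-drimenol F5. Dess–Martin oxidation gives ent-drimenal F6, and a second Wittig methylenation comes back to the route at 13.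

**Step 12.** The opening at C13 may lose stereochemical integrity if it acquires carbocation character, or a hydride or alkyl shift may compete. The fallback inverts C14 instead of C13 by purely SN2 events. It sets out from 18: Sharpless epoxidation with L-(+)-diethyl tartrate gives the (13S,14S)-epoxy alcohol [(2S,3S)-3-methyl-3-{2-[(1R,4aR,8aR)-2,5,5,8a-tetramethyl-1,4,4a,5,6,7,8,8a-octahydronaphthalen-1-yl]ethyl}oxiran-2-yl]methanol F7. Aqueous NaOH in t-BuOH at 75 °C should then effect Payne rearrangement, by intramolecular attack of the C15 alkoxide on C14 with inversion, to the terminal epoxide (2S)-2-[(2R)-oxiran-2-yl]-4-[(1R,4aR,8aR)-2,5,5,8a-tetramethyl-1,4,4a,5,6,7,8,8a-octahydronaphthalen-1-yl]butan-2-ol F8, which is not isolated. Hydroxide opens it at C15, which comes back to the route at 20.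

Further compounds
F1 | step 5 | methyl 2-{[(1R,6R)-1,3-dimethyl-2-oxo-6-(prop-1-en-2-yl)cyclohex-3-en-1-yl]methyl}prop-2-enoate | O=C1C(C)=CC[C@H](C(C)=C)[C@@]1(C)CC(=C)C(=O)OC
F2 | step 5 | methyl (4aR,8aR)-4,4,7,8a-tetramethyl-8-oxo-1,2,3,4,4a,5,8,8a-octahydronaphthalene-2-carboxylate (C2 epimers) | O=C1C(C)=CC[C@@H]2C(C)(C)CC(C(=O)OC)C[C@@]12C
F3 | step 5 | (4aR,8aR)-4,4,7,8a-tetramethyl-8-oxo-1,2,3,4,4a,5,8,8a-octahydronaphthalene-2-carboxylic acid (C2 epimers) | O=C1C(C)=CC[C@@H]2C(C)(C)CC(C(=O)O)C[C@@]12C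
F4 | step 7 | (4aR,8aR)-2,5,5,8a-tetramethyl-1-methylidene-1,4,4a,5,6,7,8,8a-octahydronaphthalene | C=C1C(C)=CC[C@@H]2C(C)(C)CCC[C@@]12C
F5 | step 7 | ent-drimenol, [(1R,4aR,8aR)-2,5,5,8a-tetramethyl-1,4,4a,5,6,7,8,8a-octahydronaphthalen-1-yl]methanol | OC[C@@H]1C(C)=CC[C@@H]2C(C)(C)CCC[C@@]12C
F6 | step 7 | ent-drimenal, (1R,4aR,8aR)-2,5,5,8a-tetramethyl-1,4,4a,5,6,7,8,8a-octahydronaphthalene-1-carbaldehyde | O=C[C@@H]1C(C)=CC[C@@H]2C(C)(C)CCC[C@@]12C
F7 | step 12 | [(2S,3S)-3-methyl-3-{2-[(1R,4aR,8aR)-2,5,5,8a-tetramethyl-1,4,4a,5,6,7,8,8a-octahydronaphthalen-1-yl]ethyl}oxiran-2-yl]methanol | OC[C@@H]1O[C@@]1(C)CC[C@@H]2C(C)=CC[C@@H]3C(C)(C)CCC[C@@]23C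
F8 | step 12 | (2S)-2-[(2R)-oxiran-2-yl]-4-[(1R,4aR,8aR)-2,5,5,8a-tetramethyl-1,4,4a,5,6,7,8,8a-octahydronaphthalen-1-yl]butan-2-ol | C1O[C@H]1[C@@](C)(O)CC[C@@H]2C(C)=CC[C@@H]3C(C)(C)CCC[C@@]23C
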